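**Plan**
Numbering follows the cembrane skeleton: C1 carries the isopropyl group, C1=C2–C3=C4 is the diene, C7 bears the acetate, C8 and C11 carry the ether bridge (oxolane, ring A) and C12 the tertiary hydroxyl; ring B is the 13-membered oxa-bridged ring.
Retrosynthetic cuts: the acetate; C2–C3 together with C4–CH3 (terminal alkyne C4≡C3H plus alkenyl iodide at C2); C5–C6 (silyl-blocked propargyl anion plus terminal C6–C7 epoxide); C12–CH3 and C13–C14 (MeMgBr on a 2-acyl-oxolane; methyl ketone enolate plus allylic bromide); ring A back to geranyl acetate.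
Forward order: ring A is made first by double Sharpless epoxidation and a Payne rearrangement/5-exo epoxide-opening cascade; the two arms are then attached; ring B is closed last by one-pot methylalumination of the alkyne and Pd-catalysed alkenyl–alkenyl coupling.
Enabling feature: C3=C4 is an E-alkene with H on C3 and CH3 on C4, which is the product pattern of a syn methylmetalation of a C4≡C3–H alkyne, and the cis-2,5-disubstituted ring A holds the C7 arm and the C12 arm on the same face.
Stereochemistry: C7, C8 and C11 come from the D-(−)-tartrate-controlled bis-epoxide (inversion at C7 in the Payne step, retention at C8, inversion at C11 on ring closure); C12 comes from Cram-chelate addition of MeMgBr; the C1=C2 geometry comes from anti carbomagnesiation of propargyl alcohol and the C3=C4 geometry from syn carboalumination.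

Key step: step 11

**Step 1**
Reactants: 1 geranyl acetate
Product: 2 (2E,6E)-8-hydroxy-3,7-dimethylocta-2,6-dien-1-yl acetate
Conditions: SeO2 (0.3 equiv), t-BuOOH (3 equiv), salicylic acid (cat.), CH2Cl2, rt
Reagents that add atoms: tert-butyl hydroperoxide, CC(C)(C)OO; selenium dioxide, O=[Se]=O
Why: SeO2/t-BuOOH allylic oxidation (ene reaction, then [2,3]-sigmatropic shift) should hydroxylate the E-methyl group of the electron-rich distal alkene, while the alkene next to the acetate is deactivated.

**Step 2**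
Reactants: 2 (2E,6E)-8-hydroxy-3,7-dimethylocta-2,6-dien-1-yl acetate
Product: 3 (2E,6E)-2,6-dimethylocta-2,6-diene-1,8-diol
Conditions: K2CO3, MeOH, rt
Reagents that add atoms: none
Why: Transesterification with methanol removes the acetate and frees the second allylic alcohol needed for the double epoxidation.

**Step 3**
Reactants: 3 (2E,6E)-2,6-dimethylocta-2,6-diene-1,8-diol
Product: 4 (2R,3R,6R,7R)-2,3:6,7-diepoxy-2,6-dimethyloctane-1,8-diol
Conditions: Ti(OiPr)4 (0.2 equiv), D-(−)-diethyl tartrate (0.3 equiv), t-BuOOH (4 equiv, anhydrous), 4 Å molecular sieves, CH2Cl2, −20 °C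
Reagents that add atoms: tert-butyl hydroperoxide, CC(C)(C)OO
Why: Double Sharpless asymmetric epoxidation, in which each E-allylic alcohol is epoxidised under reagent control by the D-(−)-tartrate to its (R,R)-epoxide (7R,8R and 11R,12R), the minor enantiomer of each event being diverted into a separable diastereomer.

**Step 4**
Reactants: 4 (2R,3R,6R,7R)-2,3:6,7-diepoxy-2,6-dimethyloctane-1,8-diol
Product: 6 (2R)-2-[(2S,5R)-5-methyl-5-[(2S)-oxiran-2-yl]oxolan-2-yl]propane-1,2-diol, via Payne-rearranged terminal epoxide 5 (not isolated)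
Conditions: NaOH (0.5 M aq.), t-BuOH, 0 °C → rt
Reagents that add atoms: none
Why: Under Payne rearrangement conditions the C6 alkoxide opens the 7,8-epoxide at C7 with inversion, and the tertiary C8 alkoxide so released attacks C11 of the 11,12-epoxide in a 5-exo-tet opening with inversion (the base-mediated counterpart of furanoid linalool oxide formation), which should give the cis-2,5-disubstituted oxolane with C7 S, C8 R, C11 S and C12 R, whereas the Payne isomer at the other end has only a tertiary carbon within 5-exo reach and merely equilibrates.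

**Step 5**
Reactants: 6 (2R)-2-[(2S,5R)-5-methyl-5-[(2S)-oxiran-2-yl]oxolan-2-yl]propane-1,2-diol
Product: 7 1-[(2S,5R)-5-methyl-5-[(2S)-oxiran-2-yl]oxolan-2-yl]ethan-1-one
Conditions: NaIO4, NaHCO3, THF/H2O, 0 °C → rt
Reagents that add atoms: none
Why: Malaprade glycol cleavage of the tertiary/primary 1,2-diol should give the C12 methyl ketone, while the terminal epoxide, which has no vicinal hydroxyl, stays intact and keeps the C7 oxygen masked.

**Step 6**
Reactants: 8 prop-2-yn-1-ol
Product: 10 (2Z)-3-iodo-2-(propan-2-yl)prop-2-en-1-ol, via alkenylmagnesium chelate 9 (not isolated)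
Conditions: i-PrMgCl (2.5 equiv), CuI (10 mol %), THF, 0 °C → rt; then I2, −20 → 0 °C
Reagents that add atoms: isopropylmagnesium chloride, CC(C)[Mg]Cl; iodine, II
Why: Copper-catalysed anti-carbomagnesiation of the magnesium propargyl alkoxide delivers isopropyl to the internal carbon and magnesium to the terminal carbon, held cis to the CH2O group in a five-membered chelate, and iodinolysis with retention should give the iodide cis to CH2OH (the future C2 cis to C14).

**Step 7**
Reactants: 10 (2Z)-3-iodo-2-(propan-2-yl)prop-2-en-1-ol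
Product: 11 (1Z)-2-(bromomethyl)-1-iodo-3-methylbut-1-ene
Conditions: CBr4, PPh3, CH2Cl2, 0 °C
Reagents that add atoms: carbon tetrabromide, BrC(Br)(Br)Br
Why: Appel bromination of the primary allylic alcohol proceeds by SN2 displacement without allylic transposition, so the alkene geometry is kept.

**Step 8**
Reactants: 7 1-[(2S,5R)-5-methyl-5-[(2S)-oxiran-2-yl]oxolan-2-yl]ethan-1-one; 11 (1Z)-2-(bromomethyl)-1-iodo-3-methylbut-1-ene
Product: 13 (4E)-4-(iodomethylidene)-5-methyl-1-[(2S,5R)-5-methyl-5-[(2S)-oxiran-2-yl]oxolan-2-yl]hexan-1-one, via lithium enolate 12 (not isolated)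
Conditions: LiN(i-Pr)2 (1.05 equiv), THF, −78 °C; then 11, DMPU, −78 → −40 °C
Reagents that add atoms: none
Why: Kinetic deprotonation should occur at the methyl group (the only other alpha position is the hindered C11 methine), and SN2 alkylation of the lithium enolate with the reactive allylic bromide forms C13–C14, the epoxide and the alkenyl iodide being inert to the enolate at this temperature.

**Step 9**
Reactants: 13 (4E)-4-(iodomethylidene)-5-methyl-1-[(2S,5R)-5-methyl-5-[(2S)-oxiran-2-yl]oxolan-2-yl]hexan-1-one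
Product: 14 (2R,5E)-5-(iodomethylidene)-6-methyl-2-[(2S,5R)-5-methyl-5-[(2S)-oxiran-2-yl]oxolan-2-yl]heptan-2-ol
Conditions: MeMgBr (3 equiv), Et2O/CH2Cl2, −78 °C; aq. NH4Cl
Reagents that add atoms: methylmagnesium bromide, C[Mg]Br
Why: Grignard addition under Cram-chelate control, in which magnesium bridges the ketone oxygen and the ring oxygen and methyl attacks from the face of the C11 hydrogen (anti to the C10 methylene), should set C12 as R.

**Step 10**
Reactants: 14 (2R,5E)-5-(iodomethylidene)-6-methyl-2-[(2S,5R)-5-methyl-5-[(2S)-oxiran-2-yl]oxolan-2-yl]heptan-2-ol; 15 trimethyl(prop-1-yn-1-yl)silane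
Product: 18 (1S)-1-[(2R,5S)-5-[(2R,5E)-2-hydroxy-5-(iodomethylidene)-6-methylheptan-2-yl]-2-methyloxolan-2-yl]pent-4-yn-1-ol, via lithiated silylpropyne 16 (not isolated), via C-silylated alkyne diol 17 (not isolated)
Conditions: 15 (3 equiv), n-BuLi (2.9 equiv), THF, −78 → −20 °C; add 14, DMPU, −78 → 0 °C; then MeOH, K2CO3, rt
Reagents that add atoms: none
Why: The silyl-blocked propargyl anion should open the monosubstituted epoxide at its CH2 terminus (C6), forming C5–C6 and releasing the C7 hydroxyl with its configuration untouched, and methanolic carbonate then cleaves the alkynyl C–Si bond.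

**Step 11**
Reactants: 18 (1S)-1-[(2R,5S)-5-[(2R,5E)-2-hydroxy-5-(iodomethylidene)-6-methylheptan-2-yl]-2-methyloxolan-2-yl]pent-4-yn-1-ol
Product: 20 (1E,3E,7S,8R,11S,12R)-8,11-epoxycembra-1,3-diene-7,12-diol (the deacetyl target), via alkenylalane 19 (not isolated)
Conditions: AlMe3 (6 equiv), Cp2ZrCl2 (1 equiv), ClCH2CH2Cl, 0 °C → rt; volatiles removed in vacuo; residue in THF added over 12 h to Pd2(dba)3 (10 mol %), P(2-furyl)3 (40 mol %), ZnCl2 (1.5 equiv), THF, 45 °C, about 1 mM; aq. potassium sodium tartrate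
Reagents that add atoms: trimethylaluminium, C[Al](C)C
Why: AlMe3 first converts both hydroxyls into dimethylaluminium alkoxides, and the methylzirconocene species formed from Cp2ZrCl2 and AlMe3 then adds methyl and metal syn across the terminal alkyne, methyl to the internal carbon C4 and metal to C3, giving after Zr-to-Al exchange the (E)-2-methylalkenylalane 19. After removal of excess AlMe3, ZnCl2 relays the alkenyl group to the alkenylpalladium iodide formed by oxidative addition of zerovalent palladium into the C2–I bond, and reductive elimination forms the C2–C3 bond with retention at both sp2 carbons. The closest known reaction type is the one-pot Zr-catalysed methylalumination/Pd-catalysed alkenyl–alkenyl Negishi coupling used for stereodefined trisubstituted dienes, together with macrocyclising Stille and Suzuki diene closures. The step closes ring B (and with it the 14-membered carbocycle) by end-to-end coupling of the two alkenyl termini at C2–C3, so that both alkenes become endocyclic. No stereocentre is created: the C3=C4 geometry follows from the syn carbometalation and the C1=C2 geometry is carried over unchanged from 10. The step needs regioselective methylmetalation (secured by the terminal alkyne; the trisubstituted iodoalkene is inert to the alane), alkenyl rather than methyl transfer (excess AlMe3 is stripped off before the catalyst is added) and ring closure rather than oligomerisation (the cis-2,5-disubstituted ring A holds both arms on one face and the alane is added slowly at high dilution).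

**Step 12**
Reactants: 20 (1E,3E,7S,8R,11S,12R)-8,11-epoxycembra-1,3-diene-7,12-diol
Product: 21 (1E,3E,7S,8R,11S,12R)-12-hydroxy-8,11-epoxycembra-1,3-dien-7-yl acetate (target)
Conditions: Ac2O, pyridine, DMAP (cat.), CH2Cl2, 0 °C → rt
Reagents that add atoms: acetic anhydride, CC(=O)OC(C)=O
Why: Nucleophile-catalysed acylation should take place at the secondary C7 hydroxyl much faster than at the tertiary C12 hydroxyl.

**Compound list**
1 | geranyl acetate, (2E)-3,7-dimethylocta-2,6-dien-1-yl acetate | CC(C)=CCC/C(C)=C/COC(C)=O | starting material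
2 | (2E,6E)-8-hydroxy-3,7-dimethylocta-2,6-dien-1-yl acetate | OC/C(C)=C/CC/C(C)=C/COC(C)=O | intermediate
3 | (2E,6E)-2,6-dimethylocta-2,6-diene-1,8-diol | OC/C(C)=C/CC/C(C)=C/CO | intermediate
4 | (2R,3R,6R,7R)-2,3:6,7-diepoxy-2,6-dimethyloctane-1,8-diol | OC[C@H]1O[C@]1(C)CC[C@H]2O[C@]2(C)CO | intermediate
5 | [(2R,3R)-3-[(3R)-3-hydroxy-3-[(2S)-oxiran-2-yl]butyl]-2-methyloxiran-2-yl]methanol (Payne isomer, present as its alkoxide) | C1O[C@@H]1[C@](C)(O)CC[C@H]2O[C@]2(C)CO | intermediate (not isolated)
6 | (2R)-2-[(2S,5R)-5-methyl-5-[(2S)-oxiran-2-yl]oxolan-2-yl]propane-1,2-diol | C1O[C@@H]1[C@@]2(C)CC[C@H](O2)[C@](C)(O)CO | intermediate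
7 | 1-[(2S,5R)-5-methyl-5-[(2S)-oxiran-2-yl]oxolan-2-yl]ethan-1-one | C1O[C@@H]1[C@@]2(C)CC[C@H](O2)C(C)=O | intermediate
8 | prop-2-yn-1-ol | C#CCO | starting material
9 | chloromagnesium (2Z)-3-(chloromagnesio)-2-(propan-2-yl)prop-2-en-1-olate | Cl[Mg]OC/C(C(C)C)=C\[Mg]Cl | intermediate (not isolated)
10 | (2Z)-3-iodo-2-(propan-2-yl)prop-2-en-1-ol | OC/C(C(C)C)=C\I | intermediate
11 | (1Z)-2-(bromomethyl)-1-iodo-3-methylbut-1-ene | BrC/C(C(C)C)=C\I | intermediate
12 | lithium 1-[(2S,5R)-5-methyl-5-[(2S)-oxiran-2-yl]oxolan-2-yl]ethen-1-olate | C1O[C@@H]1[C@@]2(C)CC[C@H](O2)C(=C)O[Li] | intermediate (not isolated)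
13 | (4E)-4-(iodomethylidene)-5-methyl-1-[(2S,5R)-5-methyl-5-[(2S)-oxiran-2-yl]oxolan-2-yl]hexan-1-one | C1O[C@@H]1[C@@]2(C)CC[C@H](O2)C(=O)CC/C(C(C)C)=C\I | intermediate
14 | (2R,5E)-5-(iodomethylidene)-6-methyl-2-[(2S,5R)-5-methyl-5-[(2S)-oxiran-2-yl]oxolan-2-yl]heptan-2-ol | C1O[C@@H]1[C@@]2(C)CC[C@H](O2)[C@](C)(O)CC/C(C(C)C)=C\I | intermediate
15 | trimethyl(prop-1-yn-1-yl)silane | CC#C[Si](C)(C)C | starting material
16 | (3-lithioprop-1-yn-1-yl)trimethylsilane | [Li]CC#C[Si](C)(C)C | intermediate (not isolated)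
17 | (1S)-1-[(2R,5S)-5-[(2R,5E)-2-hydroxy-5-(iodomethylidene)-6-methylheptan-2-yl]-2-methyloxolan-2-yl]-5-(trimethylsilyl)pent-4-yn-1-ol | C[Si](C)(C)C#CCC[C@H](O)[C@@]1(C)CC[C@H](O1)[C@](C)(O)CC/C(C(C)C)=C\I | intermediate (not isolated)
18 | (1S)-1-[(2R,5S)-5-[(2R,5E)-2-hydroxy-5-(iodomethylidene)-6-methylheptan-2-yl]-2-methyloxolan-2-yl]pent-4-yn-1-ol | C#CCC[C@H](O)[C@@]1(C)CC[C@H](O1)[C@](C)(O)CC/C(C(C)C)=C\I | intermediate
19 | (E)-2-methylalkenyl(dimethyl)alane of 18 with both hydroxyls as dimethylaluminium alkoxides | C[Al](C)/C=C(\C)CC[C@H](O[Al](C)C)[C@@]1(C)CC[C@H](O1)[C@](C)(O[Al](C)C)CC/C(C(C)C)=C\I | intermediate (not isolated)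
20 | (1E,3E,7S,8R,11S,12R)-8,11-epoxycembra-1,3-diene-7,12-diol | O[C@H]1CC/C(C)=C/C=C(/C(C)C)CC[C@@](C)(O)[C@@H]2CC[C@@]1(C)O2 | intermediate
21 | (1E,3E,7S,8R,11S,12R)-12-hydroxy-8,11-epoxycembra-1,3-dien-7-yl acetate | CC(=O)O[C@H]1CC/C(C)=C/C=C(/C(C)C)CC[C@@](C)(O)[C@@H]2CC[C@@]1(C)O2 | target

**Step count**
Total: 12 steps. Longest linear sequence: 10 steps (steps 1–5 and 8–12); steps 6 and 7 make the side fragment.

**Steps most likely to fail**

Step 11. Ring closure may be outrun by oligomerisation at the dilution that the slow aluminium-to-palladium relay tolerates. Methyl instead of alkenyl may be transferred to the alkenylpalladium iodide, or the alane may be protodemetalated before coupling. The fallback makes the diene intermolecularly and closes ring B at C13–C14 by enolate alkylation. It sets out from 6. Opening of the epoxide with an excess of lithiated 15 (THF/DMPU) would give the C-silylated alkyne triol F1, and K2CO3/MeOH the terminal alkyne triol F2. One-pot methylalumination (AlMe3, Cp2ZrCl2) and Pd(PPh3)4/ZnCl2 coupling with iodo alcohol 10 at ordinary concentration would give the (4E,6Z)-dienyl tetraol F3. NaIO4 would cleave its 1,2-diol to the keto diol F4. MsCl, LiCl and 2,4,6-collidine in DMF would convert the primary allylic alcohol selectively into the allylic chloride F5. Slow addition of F5 to LiN(SiMe3)2 (2.2 equiv) in THF at high dilution would close ring B by intramolecular C-alkylation of the methyl ketone enolate, giving the macrocyclic hydroxy ketone F6. Chelation-controlled addition of MeMgBr to F6 comes back to the route at 20.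

Step 4. The epoxy alcohol at the C13 end may also undergo Payne rearrangement and then form a six-membered ether from its C11 alkoxide. Hydroxide may open the terminal epoxide, or the new tertiary alkoxide may attack the epoxide across ring A. The fallback differentiates the two ends so that only the C6 hydroxyl can rearrange. It sets out from 2. Sharpless epoxidation with D-(−)-diethyl tartrate of the one free allylic alcohol would give the epoxy alcohol acetate F7. TBSCl/imidazole would give the silyl ether F8, and K2CO3/MeOH the allylic alcohol F9. A second Sharpless epoxidation with D-(−)-diethyl tartrate would give the mono-silylated bis-epoxide F10. NaOH/t-BuOH would then give the silylated oxolane F11 by the same Payne/5-exo sequence. Bu4NF removes the silyl group and comes back to the route at 6.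

Step 8. Proton transfer between the product ketone and the enolate may lead to double alkylation and to epimerisation at C11. The fallback alkylates a metalated hydrazone (aza-enolate) instead of the ketone enolate. It sets out from 7. Condensation with 1,1-dimethylhydrazine would give the N,N-dimethylhydrazone F12. Deprotonation at the methyl group with LiN(i-Pr)2 and alkylation with 11 would give the alkylated hydrazone F13. Hydrolysis with aqueous CuCl2 at pH 7 comes back to the route at 13.

**Further compounds**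
F1 | step 11 | (2R)-2-[(2S,5R)-5-[(1S)-1-hydroxy-5-(trimethylsilyl)pent-4-yn-1-yl]-5-methyloxolan-2-yl]propane-1,2-diol | C[Si](C)(C)C#CCC[C@H](O)[C@@]1(C)CC[C@H](O1)[C@](C)(O)CO
F2 | step 11 | (2R)-2-[(2S,5R)-5-[(1S)-1-hydroxypent-4-yn-1-yl]-5-methyloxolan-2-yl]propane-1,2-diol | C#CCC[C@H](O)[C@@]1(C)CC[C@H](O1)[C@](C)(O)CO
F3 | step 11 | (2R)-2-[(2S,5R)-5-[(1S,4E,6Z)-1,8-dihydroxy-4-methyl-7-(propan-2-yl)octa-4,6-dien-1-yl]-5-methyloxolan-2-yl]propane-1,2-diol | OC/C(C(C)C)=C\C=C(/C)CC[C@H](O)[C@@]1(C)CC[C@H](O1)[C@](C)(O)CO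
F4 | step 11 | 1-[(2S,5R)-5-[(1S,4E,6Z)-1,8-dihydroxy-4-methyl-7-(propan-2-yl)octa-4,6-dien-1-yl]-5-methyloxolan-2-yl]ethan-1-one | OC/C(C(C)C)=C\C=C(/C)CC[C@H](O)[C@@]1(C)CC[C@H](O1)C(C)=O
F5 | step 11 | 1-[(2S,5R)-5-[(1S,4E,6Z)-8-chloro-1-hydroxy-4-methyl-7-(propan-2-yl)octa-4,6-dien-1-yl]-5-methyloxolan-2-yl]ethan-1-one | ClC/C(C(C)C)=C\C=C(/C)CC[C@H](O)[C@@]1(C)CC[C@H](O1)C(C)=O
F6 | step 11 | (1E,3E,7S,8R,11S)-7-hydroxy-8,11-epoxy-20-norcembra-1,3-dien-12-one (macrocyclic C12 ketone lacking the C12 methyl) | O[C@H]1CC/C(C)=C/C=C(/C(C)C)CCC(=O)[C@@H]2CC[C@@]1(C)O2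
F7 | step 4 | (2E)-5-[(2R,3R)-3-(hydroxymethyl)-3-methyloxiran-2-yl]-3-methylpent-2-en-1-yl acetate | OC[C@@]1(C)O[C@@H]1CC/C(C)=C/COC(C)=O
F8 | step 4 | (2E)-5-[(2R,3R)-3-{[tert-butyl(dimethyl)silyl]oxymethyl}-3-methyloxiran-2-yl]-3-methylpent-2-en-1-yl acetate | CC(C)(C)[Si](C)(C)OC[C@@]1(C)O[C@@H]1CC/C(C)=C/COC(C)=O
F9 | step 4 | (2E)-5-[(2R,3R)-3-{[tert-butyl(dimethyl)silyl]oxymethyl}-3-methyloxiran-2-yl]-3-methylpent-2-en-1-ol | CC(C)(C)[Si](C)(C)OC[C@@]1(C)O[C@@H]1CC/C(C)=C/CO
F10 | step 4 | [(2R,3R)-3-[2-[(2R,3R)-3-{[tert-butyl(dimethyl)silyl]oxymethyl}-3-methyloxiran-2-yl]ethyl]-3-methyloxiran-2-yl]methanol | CC(C)(C)[Si](C)(C)OC[C@@]1(C)O[C@@H]1CC[C@@]2(C)O[C@@H]2CO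
F11 | step 4 | (2R)-1-{[tert-butyl(dimethyl)silyl]oxy}-2-[(2S,5R)-5-methyl-5-[(2S)-oxiran-2-yl]oxolan-2-yl]propan-2-ol | C1O[C@@H]1[C@@]2(C)CC[C@H](O2)[C@](C)(O)CO[Si](C)(C)C(C)(C)C
F12 | step 8 | N,N-dimethylhydrazone of 7 | C1O[C@@H]1[C@@]2(C)CC[C@H](O2)C(C)=NN(C)C
F13 | step 8 | N,N-dimethylhydrazone of 13 | C1O[C@@H]1[C@@]2(C)CC[C@H](O2)C(=NN(C)C)CC/C(C(C)C)=C\I
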